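The runs are simulated with made-up constants; the scatter is artificial.

No constants are known yet, so the runs have to serve. Reagent stands at 0.100 M against 0.200 M of the two substrates together, which makes it the limiting reagent.

| flask | starting material | reagent | second substrate | temperature | remark | time |
|---|---|---|---|---|---|---|
| Saturday's | 0.10 M | 0.10 M | 0.10 M | 10 °C | run made earlier |  |
| Tuesday's | 0.10 M | 0.10 M | 0.14 M | 25 °C | run made earlier |  |
| Sunday's | 0.10 M | 0.10 M | 0.22 M | 10 °C | run made earlier |  |
| amber | 0.10 M (fed, over 12 h) | 0.100 M | 0.100 M | 25 °C | all else is in the flask from the start; the feed brings no volume worth counting | 15 h |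
| blue | 0.10 M | 0.100 M | 0.100 M (fed, over 12 h) |  | the addition at −15 °C, then warmed to 25 °C; the feed brings no volume worth counting | 15 h |
| grey | 0.10 M | 0.100 M | 0.100 M (in portions, 4, over 12 h) | 25 °C | first portion at the start, last at 12 h | 15 h |
| green | 0.10 M | 0.100 M | 0.100 M | 25 °C | everything together at the start | 15 h |

| run | time / h | target / % | over-reaction product / % |
|---|---|---|---|
| Saturday's | 3.00 | 26.3 | 14.8 |
| Saturday's | 5.00 | 24.0 | 18.3 |
| Saturday's | 8.00 | 23.8 | 20.4 |
| Saturday's | 10.0 | 19.7 | 24.5 |
| Saturday's | 12.0 | 22.6 | 24.3 |
| Saturday's | 15.0 | 19.4 | 25.9 |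
| Saturday's | 20.0 | 15.8 | 27.8 |
| Tuesday's | 0.667 | 23.3 | 11.6 |
| Tuesday's | 1.00 | 26.5 | 17.7 |
| Tuesday's | 1.50 | 24.0 | 20.6 |
| Tuesday's | 2.50 | 19.0 | 24.7 |
| Tuesday's | 4.00 | 11.9 | 26.5 |
| Tuesday's | 6.00 | 10.2 | 32.0 |
| Tuesday's | 10.0 | 4.5 | 31.8 |
| Sunday's | 1.33 | 20.3 | 3.9 |
| Sunday's | 2.00 | 24.5 | 7.4 |
| Sunday's | 3.00 | 25.3 | 10.0 |
| Sunday's | 5.00 | 23.1 | 12.8 |
| Sunday's | 8.00 | 21.2 | 15.4 |
| Sunday's | 12.0 | 19.8 | 18.4 |
| Sunday's | 20.0 | 13.7 | 19.9 |

(standard deviation of a reading: 1 percentage point)

- the numbers in the tables scatter by 1 percentage point (one standard deviation)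

* the flask that comes out highest in share of target in target plus over-reaction product, or "all alike" when all lie within 1.5 percentage points (amber / blue / grey / green / all alike)
* share of target in target plus over-reaction product at the end, amber
* share of target in target plus over-reaction product at the end, blue
* share of target in target plus over-reaction product at the end, grey
* share of target in target plus over-reaction product at the end, green

A bench rule says that target is safe once the limiting reagent is spent. To test it, take target as holding one reagent and over-reaction product as holding two, an assumption here. Tuesday's target plus over-reaction product read 0.0446 M at 1.50 h. The border is a ratio: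

charged [reagent] / (2 × [target + over-reaction product]) = 1.12

The ratio stands above one, so the charge could pay for every product as over-reaction product, and the rule stops here. The reagent standing elsewhere can be read as a balance:

1 − ([target] + 2[over-reaction product]) / charged [reagent] = 31.9% (Tuesday's, 10.0 h)

This is the reagent reserve, the part of the charge in neither product, as a reading. Sunday's run, whose second substrate stands at 0.22 M, reads 46.5%. That is more than Saturday's 28.6% with 0.10 M, so second substrate appears to hold reagent.

This reckoning expects the least reserve in grey, whose second substrate comes in portions, and so puts grey last among the flasks held at 25 °C. Blue's cold stage lies outside it.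

The forecast gives amber 8%, blue 38%, grey 15% and green 5%, with blue highest, and holds that the share “depends mainly on product age”. It puts grey above amber and green, where the reckoning here puts it below them.

The flasks give amber 19.8%, blue 33.8%, grey 5.39% and green 7.60%, with blue highest. Grey ends with second product at 0.00842 M, less than green's 0.0159 M. The reserve at the end reads 11.7% in grey, 21.2% in green and 32.6% in amber, and the shares of these three rise in the same order.

    starting material + reagent ⇌ target (K = 50.0 M⁻¹, k = 0.260 M⁻¹ min⁻¹, Ea = 71.0 kJ mol⁻¹, ΔH = −26.0 kJ mol⁻¹)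
    second substrate + reagent ⇌ second product (K = 31.0 M⁻¹, k = 0.0640 M⁻¹ min⁻¹, Ea = 60.0 kJ mol⁻¹, ΔH = −18.0 kJ mol⁻¹)
    reagent + target → over-reaction product (k = 0.310 M⁻¹ min⁻¹, Ea = 71.0 kJ mol⁻¹)
    2 starting material → self-condensation product (k = 0.0360 M⁻¹ min⁻¹, Ea = 51.0 kJ mol⁻¹)
    reagent → decomposition product (k = 5.50 × 10⁻⁶ min⁻¹, Ea = 114 kJ mol⁻¹)
    (constants at 25 °C)

Take a flask like blue but with 0.40 M starting material. Tuesday's reserve of 31.9%, carried over although that run had other charges, leaves 0.0681 M of reagent for the two products. So target plus twice the over-reaction product comes to 17.0% of that charge. Computed, target 7.25% and twice the over-reaction product 6.86% sum to 21.0%, above that figure. The reserve of this flask reads 16.1%, and its share is 51.4%.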